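At 5.0 h I read the north flask, the flask asked about, and asked what had become of the substrate charged.

| flask | substrate | partner | remark | time |
|---|---|---|---|---|
| north | 0.20 M | 1 equiv | the very flask that is asked about, followed so far |  |
| flask | 0.20 M | 1.00 equiv |  | 5.0 h |

north run (percent of the substrate charged)

| time / h | target / % | substrate / % |
|---|---|---|
| 0.417 | 53.7 | 43.7 |
| 0.667 | 66.4 | 26.2 |
| 1.00 | 70.0 | 20.3 |
| 2.00 | 68.1 | 13.9 |
| 3.00 | 65.9 | 11.6 |
| 5.00 | 62.1 | 7.6 |

(each reading ± 0.3 percentage points)

- removed target is counted in
- additions bring no volume worth counting

- Wednesday's: change nothing and wait 10 h more
- Friday's: at 5.0 h add substrate, 50.0 % of the amount charged, then wait 10 h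
- Monday's: at 5.0 h add partner, 50.0 % of the amount charged, then wait 10 h
- Thursday's: at 5.0 h take out 90 % of the target then present, then wait 10 h

* target, in percent of the substrate first charged, at 5.0 h
* the option that brings most further target ("none" if no option brings more than 2 percentage points) (Wednesday's / Friday's / Monday's / Thursday's / none)
* target present, with what was taken out counted in, in percent of the substrate first charged, after Monday's
* target present, with what was taken out counted in, in percent of the substrate first charged, after Thursday's

1. From 2.00 h to 5.00 h, target fell by 6 percentage points and substrate by 6.3 points, so I read a loss taking one of each. That let me undo the loss by arithmetic. At 5.00 h the readings gave 77.2 % of delivered target: the whole charge plus target minus substrate, divided by two, which counts substrate that ever became target, whether it remains target or was lost since.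

2. First reading: at 0.417 h, delivered target already read 55.0 % against 53.7 % of target standing, so the readings put the loss so far at 1.3 points.

3. Middle: it read 74.9 % at 1.00 h and 77.1 % at 2.00 h, and had moved by 0.15 points by 5.00 h, with substrate still reading 7.6 %. I took partner, unread, as the limiting reagent, and supposed some had gone elsewhere, delivery standing below the charge.

4. End: with delivery reading flat, I reckoned that each point of substrate left would cost a point of target, so waiting heads for an estimated floor of 54.5 %. New partner could instead raise target towards an estimated ceiling of 69.7 %. I therefore chose Monday's.

5. The forecast gave 62.1 % now, Monday's as best, 68.5 % after Monday's and 61 % after Thursday's, holding that “Something has run out, most likely the partner through an unseen sink”.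

6. The flask gave 61.7 % now and Monday's as best, with a gain of 6.7 points. It reached 68.4 % after Monday's and 60.4 % after Thursday's.

    partner → decomposed reagent (k = 0.0111 /min)
    substrate + partner → target (k = 0.0104 /M/min)
    substrate + target → side product (k = 0.0276 /M/min)
    substrate + partner + target → 2 target (k = 7.91 /M²/min)

7. Recounted from the simulated amounts, this flask's delivered target was 77.2 % at 5.0 h and 77.2 % at 50.0 h, when target stood at 54.3 %. At 5.0 h, with partner at 0 %, delivery amounted to 0.154 M, and decomposed reagent added 0.0457 M, making 0.200 M. The neighbour flask with 0.400 equiv of partner held 9.81 % target and 58.9 % substrate, so it had delivered 25.5 %, or 0.0509 M, and with 0.0291 M of decomposed reagent that came to 0.0800 M.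

The earlier runs and the new flask were computed for an exercise.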